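Ring C is cut at C4–C4a and O1–C2, so ring A comes from 1,2,3-trimethoxybenzene and C2–C4 plus ring B from an arylpropioloyl chloride. The feature exploited is ring A itself: O1 on C8a and the methoxy groups on C8 and C7 form a contiguous trioxygenated arene whose acylation site (para to the C7 oxygen, ortho to the C8a oxygen) is C4a. In one operation aluminium chloride should acylate that carbon, remove the methyl from the flanking oxygen by chelation and close the pyranone 6-endo onto the ynone. The precursor is 3-(3-acetoxy-4,5-dimethoxyphenyl)propioloyl chloride, the acetate masking the 3'-OH and deactivating ring B.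

Key step: step 6

Assumption: the target has no stereocentre and no stereogenic axis, so it is one achiral compound and no step needs stereocontrol.

Design remark: the temporary silyl ether is removed in the alkaline work-up of the carboxylation, so the change of protecting group costs no separate step. Any acetate lost in step 6 gives the target itself and converges in step 7.

Step 1
Reactants: 1 3-hydroxy-4,5-dimethoxybenzaldehyde
Product: 2 3-[(tert-butyldimethylsilyl)oxy]-4,5-dimethoxybenzaldehyde
Conditions: TBSCl, imidazole, DMF, rt
Reagents that add atoms: tert-butyldimethylsilyl chloride, CC(C)(C)[Si](C)(C)Cl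
Why: Standard silylation of a phenol, which removes the acidic OH that would otherwise consume the ylide of step 2 and the butyllithium of step 3.

Step 2
Reactants: 2 3-[(tert-butyldimethylsilyl)oxy]-4,5-dimethoxybenzaldehyde
Product: 3 tert-butyl[5-(2,2-dibromoethenyl)-2,3-dimethoxyphenoxy]dimethylsilane
Conditions: CBr4, PPh3, Zn dust, CH2Cl2, rt (ylide formed first), then 2, rt
Reagents that add atoms: carbon tetrabromide, BrC(Br)(Br)Br
Why: Ramirez dibromo-olefination (first half of the Corey–Fuchs homologation) of an aromatic aldehyde under neutral conditions that leave the aryl silyl ether intact.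

Step 3
Reactants: 3 tert-butyl[5-(2,2-dibromoethenyl)-2,3-dimethoxyphenoxy]dimethylsilane
Product: 6 3-(3-hydroxy-4,5-dimethoxyphenyl)prop-2-ynoic acid, via lithium arylacetylide 4 (not isolated), via lithium silyloxyarylpropiolate 5 (not isolated)
Conditions: n-BuLi (2.2 equiv), THF, −78 °C; CO2, −78 °C → rt; then 2 M NaOH, MeOH, rt; HCl to pH 2, 0 °C
Reagents that add atoms: carbon dioxide, O=C=O
Why: Second half of the Corey–Fuchs sequence (bromine–lithium exchange, Fritsch–Buttenberg–Wiechell rearrangement, carboxylation of the lithium acetylide), after which the base-labile aryl silyl ether is cleaved by the aqueous methanolic hydroxide of the work-up and the hydroxy acid is obtained by acid–base extraction.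

Step 4
Reactants: 6 3-(3-hydroxy-4,5-dimethoxyphenyl)prop-2-ynoic acid
Product: 7 3-[3-(acetyloxy)-4,5-dimethoxyphenyl]prop-2-ynoic acid
Conditions: Ac2O, 2 M aq NaOH, 0 °C; then cold 2 M HCl to pH 2
Reagents that add atoms: acetic anhydride, CC(=O)OC(C)=O
Why: Schotten–Baumann acetylation: in cold aqueous base the phenoxide is acetylated much faster than the carboxylate, any mixed anhydride hydrolyses, and acidification should give the acetoxy acid, as is routine for phenolic acids.

Step 5
Reactants: 7 3-[3-(acetyloxy)-4,5-dimethoxyphenyl]prop-2-ynoic acid
Product: 8 3-[3-(acetyloxy)-4,5-dimethoxyphenyl]prop-2-ynoyl chloride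
Conditions: (COCl)2, DMF (cat.), CH2Cl2, 0 °C → rt; concentrate, use crude at once
Reagents that add atoms: oxalyl chloride, O=C(Cl)C(=O)Cl
Why: Vilsmeier-catalysed acid chloride formation with oxalyl chloride, which works on arylpropiolic acids at or below room temperature, gives only volatile by-products and leaves the aryl acetate untouched.

Step 6
Reactants: 8 3-[3-(acetyloxy)-4,5-dimethoxyphenyl]prop-2-ynoyl chloride; 9 1,2,3-trimethoxybenzene
Product: 12 3'-(acetyloxy)-4',5',7,8-tetramethoxyflavone, via trimethoxyphenyl ynone 10 (not isolated), via dichloroaluminium phenoxide ynone 11 (not isolated)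
Conditions: AlCl3 (3 equiv), 9 (2.5 equiv), CH2Cl2, −20 °C → rt; ice/1 M HCl
Reagents that add atoms: none
Why: Proposed new method: aluminium chloride ionises 8 to an alkynoyl acylium that attacks 9 at C4 (para to one outer methoxy, ortho to the other; C4 and C6 are equivalent) to give ynone 10 and the C4–C4a bond; aluminium then chelates the ketone and the adjacent methoxy, chloride removes that methyl as chloromethane to give phenoxide 11, and the phenoxide oxygen adds to the activated ynone β-carbon to form O1–C2, the hydrogen chloride released in the acylation protonating C3. The closest known reactions are Friedel–Crafts acylation of arenes with arylpropioloyl chlorides, aluminium chloride acylation of 1,2,3-trimethoxybenzene with chelation-controlled loss of the ortho methyl, and acid-promoted cyclisation of o-hydroxyaryl or o-methoxyaryl ynones to flavones; joining them in one flask is the new part. The pyranone closes by 6-endo-dig oxa-Michael addition (attack by the methoxy oxygen first, followed by demethylation of the oxonium, would give the same product). No stereocentre is formed. Selectivity for 9 over ring B rests on the excess of 9 and on the acetoxy and ynoyl groups that deactivate ring B; attack at the acyl carbon and not at the β-carbon rests on the hard character of the acylium; cleavage of one methyl only rests on the ketone chelate together with limited aluminium chloride and temperature; and 6-endo over 5-exo closure rests on carbonyl complexation, which places positive charge on the benzylic β-carbon stabilised by the 4'-methoxy group.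

Step 7
Reactants: 12 3'-(acetyloxy)-4',5',7,8-tetramethoxyflavone
Product: 13 3'-hydroxy-4',5',7,8-tetramethoxyflavone
Conditions: K2CO3 (0.3 equiv), MeOH/CH2Cl2, rt; dilute aq NH4Cl
Reagents that add atoms: none
Why: Base-catalysed transesterification (methanolysis) of an aryl acetate is fast at room temperature and should leave the flavone and the methyl ethers untouched.

Compound list
1 | 3-hydroxy-4,5-dimethoxybenzaldehyde | COc1cc(C=O)cc(O)c1OC | starting material
2 | 3-[(tert-butyldimethylsilyl)oxy]-4,5-dimethoxybenzaldehyde | COc1cc(C=O)cc(O[Si](C)(C)C(C)(C)C)c1OC | intermediate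
3 | tert-butyl[5-(2,2-dibromoethenyl)-2,3-dimethoxyphenoxy]dimethylsilane | COc1cc(C=C(Br)Br)cc(O[Si](C)(C)C(C)(C)C)c1OC | intermediate
4 | lithium {3-[(tert-butyldimethylsilyl)oxy]-4,5-dimethoxyphenyl}ethynide | COc1cc(C#C[Li])cc(O[Si](C)(C)C(C)(C)C)c1OC | intermediate
5 | lithium 3-{3-[(tert-butyldimethylsilyl)oxy]-4,5-dimethoxyphenyl}prop-2-ynoate | COc1cc(C#CC(=O)[O-])cc(O[Si](C)(C)C(C)(C)C)c1OC.[Li+] | intermediate
6 | 3-(3-hydroxy-4,5-dimethoxyphenyl)prop-2-ynoic acid | COc1cc(C#CC(=O)O)cc(O)c1OC | intermediate
7 | 3-[3-(acetyloxy)-4,5-dimethoxyphenyl]prop-2-ynoic acid | COc1cc(C#CC(=O)O)cc(OC(C)=O)c1OC | intermediate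
8 | 3-[3-(acetyloxy)-4,5-dimethoxyphenyl]prop-2-ynoyl chloride | COc1cc(C#CC(=O)Cl)cc(OC(C)=O)c1OC | intermediate
9 | 1,2,3-trimethoxybenzene | COc1cccc(OC)c1OC | starting material
10 | 3-[3-(acetyloxy)-4,5-dimethoxyphenyl]-1-(2,3,4-trimethoxyphenyl)prop-2-yn-1-one | COc1cc(C#CC(=O)c2ccc(OC)c(OC)c2OC)cc(OC(C)=O)c1OC | intermediate
11 | dichloroaluminium 6-{3-[3-(acetyloxy)-4,5-dimethoxyphenyl]prop-2-ynoyl}-2,3-dimethoxyphenoxide | COc1cc(C#CC(=O)c2ccc(OC)c(OC)c2O[Al](Cl)Cl)cc(OC(C)=O)c1OC | intermediate
12 | 3'-(acetyloxy)-4',5',7,8-tetramethoxyflavone [5-(7,8-dimethoxy-4-oxo-4H-chromen-2-yl)-2,3-dimethoxyphenyl acetate] | COc1cc(-c2cc(=O)c3ccc(OC)c(OC)c3o2)cc(OC(C)=O)c1OC | intermediate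
13 | 3'-hydroxy-4',5',7,8-tetramethoxyflavone [2-(3-hydroxy-4,5-dimethoxyphenyl)-7,8-dimethoxy-4H-chromen-4-one] | COc1cc(-c2cc(=O)c3ccc(OC)c(OC)c3o2)cc(O)c1OC | target

Total step count: 7
Longest linear sequence: 7 steps (1 → 2 → 3 → 6 → 7 → 8 → 12 → 13); arene 9 is purchased and enters in step 6.

Steps most likely to fail

Step 6. The arene may add to the β-carbon of the ynoyl electrophile instead of the acyl carbon, or ring B may be acylated. The sequence may stall after acylation without cleavage of the methyl ether, or further methyl ethers may be cleaved. The acetate may migrate or be lost, and closure may go 5-exo. The fallback uses only known chemistry and builds ring C from a chalcone instead of an ynone. It sets out from 9, which on Friedel–Crafts acetylation with acetyl chloride and aluminium chloride in dichloromethane at room temperature (acylation with chelation-assisted loss of the flanking methyl) should give 1-(2-hydroxy-3,4-dimethoxyphenyl)ethan-1-one F1. Claisen–Schmidt condensation of F1 with aldehyde 1 (KOH in excess, EtOH, rt) should give (E)-1-(2-hydroxy-3,4-dimethoxyphenyl)-3-(3-hydroxy-4,5-dimethoxyphenyl)prop-2-en-1-one F2. Oxidative cyclisation of F2 with catalytic iodine in DMSO at about 120 °C closes the pyranone and comes back to the route at 13.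

Step 5. Hydrogen chloride may add across the activated triple bond, or the ynoyl chloride may decompose on concentration. The fallback avoids the acid chloride. It sets out from 7, which with trifluoroacetic anhydride in dichloromethane should form 3-[3-(acetyloxy)-4,5-dimethoxyphenyl]prop-2-ynoic trifluoroacetic anhydride F3 in the flask. With catalytic phosphoric acid this mixed anhydride acylates 9 (mixed-anhydride Friedel–Crafts acylation of an activated arene) to give the ynone, this time isolated. The fallback comes back to the route at 10, which is then treated with the aluminium chloride of step 6 for methyl ether cleavage and ring closure.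

Step 3. The rearrangement or carboxylation of the acetylide may be incomplete, butyllithium may attack the silyl ether, or silyl cleavage in the work-up may be incomplete. The fallback avoids organolithium chemistry and the protecting group. It sets out from 1, which under Ohira–Bestmann homologation (dimethyl (1-diazo-2-oxopropyl)phosphonate, K2CO3, MeOH, rt; the phenoxide is meta to the aldehyde and barely deactivates it) should give 5-ethynyl-2,3-dimethoxyphenol F4. Silver-catalysed carboxylation of the terminal alkyne (AgI cat., Cs2CO3, CO2 1 atm, DMF, 50 °C; then HCl) comes back to the route at 6.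

Further compounds
F1 | step 6 | 1-(2-hydroxy-3,4-dimethoxyphenyl)ethan-1-one | CC(=O)c1ccc(OC)c(OC)c1O
F2 | step 6 | (E)-1-(2-hydroxy-3,4-dimethoxyphenyl)-3-(3-hydroxy-4,5-dimethoxyphenyl)prop-2-en-1-one | COc1cc(/C=C/C(=O)c2ccc(OC)c(OC)c2O)cc(O)c1OC
F3 | step 5 | 3-[3-(acetyloxy)-4,5-dimethoxyphenyl]prop-2-ynoic trifluoroacetic anhydride | COc1cc(C#CC(=O)OC(=O)C(F)(F)F)cc(OC(C)=O)c1OC
F4 | step 3 | 5-ethynyl-2,3-dimethoxyphenol | COc1cc(C#C)cc(O)c1OC
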